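**Clock power.** Half-times of 20.5 min in the zeta run and 17.1 min in the gamma run, taken between readings, differ by a factor of 1.20 for a starting material charge 1.50 times the zeta charge. I work in base-ten logarithms, and the ratio of those two logarithms is 0.448. That is my clock power, the power of the starting material charge by which the time to convert half of that charge shrinks at fixed coupling partner.

| flask | starting material | coupling partner | time |
|---|---|---|---|
| zeta | 0.600 M | 0.720 M |  |
| eta | 0.600 M | 1.40 M |  |
| gamma | 0.900 M | 0.720 M |  |
| theta | 0.200 M | 1.40 M | 35 min |

| zeta run: time / min | zeta run: [product] / M | eta run: time / min | eta run: [product] / M | gamma run: time / min | gamma run: [product] / M |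
|---|---|---|---|---|---|
| 4.4 | 0.007 | 4.4 | 0.046 | 4.4 | 0.023 |
| 8.8 | 0.053 | 8.8 | 0.263 | 8.8 | 0.144 |
| 13 | 0.132 | 13 | 0.404 | 13 | 0.322 |
| 18 | 0.261 | 18 | 0.479 | 18 | 0.479 |
| 22 | 0.324 | 22 | 0.510 | 22 | 0.558 |
| 26 | 0.391 | 26 | 0.546 | 26 | 0.615 |
| 31 | 0.436 | 31 | 0.552 | 31 | 0.653 |
| 35 | 0.469 | 35 | 0.571 | 35 | 0.667 |

(standard deviation of a reading: 0.005 M)

- the power of [starting material] that the first rate follows, about the charge of the zeta run; measure it at two percent of starting material made into product (one fixed amount of product, the same in the runs compared)
- the power of [coupling partner] that the first rate follows, about the charge of the zeta run; measure it at two percent of starting material made into product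
- product in the theta run at 35 min, as a share of the starting material charged

- Overall: starting material + coupling partner -> product.
- Constant volume, constant temperature.
- Readings of a species count what is bound in complexes too.
- An order is taken over about fifteen percent of the charge, up and down.

**First rates.** I compare clocks at one fixed amount of product, the 0.053 M of the second zeta reading, taken at 8.8 min. Between readings, the gamma run reaches that amount at 5.49 min and the eta run at 4.54 min. The same logarithms give me orders of 1.16 in starting material and 0.995 in coupling partner. These are rough values: I read them at that later amount, across the full gaps between charges.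

**Theta curve.** The theta run has the coupling partner charge of the eta run. So I draw it as the eta curve at a third of the height, with its clock stretched by 1.64. The first two eta readings, so mapped, give an early theta slope of 0.0101 M min⁻¹. The knee comes before that stretch of curve: the first eta reading lands at 0.0153 M and 7.20 min. The curve crosses a quarter of its charge at 10.6 min and half at 16.2 min.

Dividing 35 min by the stretch gives 21.4 min on the eta clock. Between eta readings, that is 0.505 M, so I commit to 84.2%. The ceiling is 0.200 M: starting material is the limiting reagent, below the 1.40 M of coupling partner.

**The forecast.** It gives orders of 1.05 and 0.95 and a yield of 85%, judging for theta “so autocatalysis is weak”. Its yield stands 0.80 percentage points above mine.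

**The flask.** The theta run gives 79.1%, with orders of 0.87 and 1.0.

    starting material ⇌ intermediate + by-product (0.09300 min⁻¹, 0.9660 L mol⁻¹ min⁻¹)
    intermediate + coupling partner → product (0.02358 L mol⁻¹ min⁻¹)
    starting material + coupling partner + product → 2 product (1.110 L² mol⁻² min⁻¹)
    coupling partner + by-product ⇌ reagent-by-product salt, settled at all times (1.320 L mol⁻¹)

The forecast's yield is what one gets from the zeta run with its clock scaled as if first order in everything but starting material. The step taking starting material, coupling partner and product to two product moves the readings by 69 times the scatter, root mean square. Read back on the eta readings, 79.1% gives the theta run a clock power of 0.620, against my 0.448. My clock power stretches the gamma quarter-time of 10.9 min to 13.1 min for the zeta run, whose readings cross 0.150 M at 13.7 min.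

All runs stem from a simulated flask with made-up constants; noise was put on by code.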